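**Retrosynthetic overview** (oxolane locants: O1, C2 pentyl, C3 hydroxyl, C4 methylene, C5 side chain; C1′ is the ester-bearing carbinol carbon)
- End game: the C1′ tetradecanoate is put on while C3–OH is masked as a 2-naphthylmethyl ether, and C3–OH is freed last.
- Key disconnection: the oxolane is cut at C3–C4 and O1–C2 into a three-atom unit O1–C5–C4 (a terminal epoxide used with reversed polarity as a β-lithio alkoxide) and a two-carbon unit C3–C2 ((R)-2-chloroheptanal). The oxolane is the only ring and is formed in this step.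
- Enabling feature: ring oxygen O1 on C5 sits next to the unsubstituted ring methylene C4 (a hidden terminal epoxide), and the C3 hydroxyl is vicinal to the O1-bearing C2 (a hidden α-chloro aldehyde: C3 is the carbonyl carbon, C2 the C–Cl centre displaced with inversion).
- Fragments: the epoxide with the C5 and C1′ stereocentres comes from (R,R)-1,2:3,4-diepoxybutane and oct-7-enyl Grignard reagent; the chloro aldehyde comes from heptanal by enamine-catalysed chlorination.

Key step: step 4

Assumption: (2R,2′R)-2,2′-bioxirane (the D-threitol-derived enantiomer of 1,2:3,4-diepoxybutane) is taken as a purchasable chiral-pool reagent.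

**Step 1**
Reactants: 1 8-bromooct-1-ene; 2 (2R,2′R)-2,2′-bioxirane
Product: 4 (1R)-1-[(2R)-oxiran-2-yl]dec-9-en-1-ol, via oct-7-en-1-ylmagnesium bromide 3 (not isolated)
Conditions: 1, Mg, THF, 40 °C; then CuI (10 mol %), 2 (2 equiv), THF, –40 → –20 °C
Reagents that add atoms: none
Why: Copper-catalysed Grignard opening of a terminal epoxide at its unsubstituted carbon (SN2) is reliable, the excess of bis-epoxide should enforce mono-opening, and both stereocentres of 4 come unchanged from the chiral-pool bis-epoxide.

**Step 2**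
Reactants: 4 (1R)-1-[(2R)-oxiran-2-yl]dec-9-en-1-ol
Product: 5 (2R)-2-[(1R)-1-(methoxymethoxy)dec-9-en-1-yl]oxirane
Conditions: MOMCl, i-Pr2NEt, CH2Cl2, 0 °C → rt
Reagents that add atoms: chloromethyl methyl ether, COCCl
Why: O-Alkylation of the secondary alcohol with the α-chloro ether under amine base (MOM ether formation) should leave the epoxide intact and gives a protecting group that cannot migrate and should survive the arene radical anion and the organolithium of step 4.

**Step 3**
Reactants: 6 heptanal
Product: 7 (2R)-2-chloroheptanal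
Conditions: (5R)-5-benzyl-2,2,3-trimethylimidazolidin-4-one·TFA (5 mol %), 2,3,4,5,6,6-hexachlorocyclohexa-2,4-dien-1-one (1.2 equiv), acetone, –30 °C
Reagents that add atoms: 2,3,4,5,6,6-hexachlorocyclohexa-2,4-dien-1-one, O=C1C(Cl)=C(Cl)C(Cl)=C(Cl)C1(Cl)Cl
Why: Enamine-catalysed electrophilic α-chlorination of a linear aldehyde, in which the benzyl group of the (5R)-catalyst shields one face of the E-enamine so that chlorine should arrive on the other face and set the (R)-centre; the labile product is dried and used at once as a solution.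

**Step 4**
Reactants: 5 (2R)-2-[(1R)-1-(methoxymethoxy)dec-9-en-1-yl]oxirane; 7 (2R)-2-chloroheptanal
Product: 11 (2S,3S,5R)-5-[(1R)-1-(methoxymethoxy)dec-9-en-1-yl]-2-pentyloxolan-3-ol, via β-lithio alkoxide 8 (not isolated), via dilithium dialkoxide 9 (not isolated), via chloro diol 10 (not isolated)
Conditions: lithium 4,4′-di-tert-butylbiphenylide (2.1 equiv), THF, –78 °C; then 7 (1.2 equiv), –78 °C; AcOH (2.5 equiv), –78 °C → rt; then MeOH–H2O (1:1), 100 °C, sealed vessel
Reagents that add atoms: none
Why: Two-electron reduction of the terminal epoxide of 5 by the arene radical anion cleaves the O–CH2 bond to give the secondary alkoxide and primary carbanion of 8 (an epoxide carbon of reversed polarity, stable at –78 °C because β-elimination would have to expel an oxide dianion), 8 adds to the aldehyde carbon of 7 to form the C3–C4 bond (9), cold protonation gives chloro diol 10, and on heating the C5 hydroxyl displaces the secondary chloride to form the O1–C2 bond. The closest known reaction types are the reductive lithiation of epoxides to β-lithio alkoxides and their addition to aldehydes, the 1,2-anti-selective addition of organolithiums to α-chloro aldehydes, and the neutral thermal cyclisation of 4-chloro-1,3-diols to 3-hydroxyoxolanes, here run in one flask. The oxolane closes by a 5-exo-tet SN2 displacement. C3 is set in the addition by the neighbouring C–Cl centre (polar Felkin–Anh/Cornforth model, giving the 1,2-anti chlorohydrin), C2 is set by inversion of that C–Cl centre in the ring closure, which places pentyl cis to the C3 hydroxyl, and C5 and C1′ are carried in unchanged from 5. The step needs primary-carbanion regioselectivity in the epoxide cleavage (secured by the terminal epoxide), addition instead of enolisation of 7 (secured by –78 °C and the high carbonyl reactivity of an α-chloro aldehyde), and oxolane instead of oxirane formation from 10 (secured by protonating both alkoxides cold before heating, the LiOAc formed buffering the HCl so that the MOM ether should survive).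

**Step 5**
Reactants: 11 (2S,3S,5R)-5-[(1R)-1-(methoxymethoxy)dec-9-en-1-yl]-2-pentyloxolan-3-ol
Product: 12 2-({[(2S,3S,5R)-5-[(1R)-1-(methoxymethoxy)dec-9-en-1-yl]-2-pentyloxolan-3-yl]oxy}methyl)naphthalene
Conditions: NaH, 2-(bromomethyl)naphthalene, n-Bu4NI (cat.), THF–DMF, 0 °C → rt
Reagents that add atoms: 2-(bromomethyl)naphthalene, BrCc1ccc2ccccc2c1
Why: Williamson etherification of the sodium alkoxide with a reactive benzylic bromide caps the only free hydroxyl with a group that should survive acid and acylation and can be removed oxidatively in the presence of an ester and a terminal alkene.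

**Step 6**
Reactants: 12 2-({[(2S,3S,5R)-5-[(1R)-1-(methoxymethoxy)dec-9-en-1-yl]-2-pentyloxolan-3-yl]oxy}methyl)naphthalene
Product: 13 (1R)-1-[(2R,4S,5S)-4-(naphthalen-2-ylmethoxy)-5-pentyloxolan-2-yl]dec-9-en-1-ol
Conditions: conc. HCl (cat.), MeOH, 45 °C
Reagents that add atoms: none
Why: Acid-catalysed acetal exchange with methanol removes the MOM group, while the arylmethyl ether, the oxolane and the isolated alkene should be inert to dilute methanolic HCl.

**Step 7**
Reactants: 13 (1R)-1-[(2R,4S,5S)-4-(naphthalen-2-ylmethoxy)-5-pentyloxolan-2-yl]dec-9-en-1-ol; 14 tetradecanoyl chloride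
Product: 15 (1R)-1-[(2R,4S,5S)-4-(naphthalen-2-ylmethoxy)-5-pentyloxolan-2-yl]dec-9-en-1-yl tetradecanoate
Conditions: pyridine, DMAP (cat.), CH2Cl2, 0 °C → rt
Reagents that add atoms: none
Why: DMAP-catalysed acylation (nucleophilic acyl substitution through the N-acylpyridinium salt) of the single free secondary alcohol installs the ester with retention at C1′.

**Step 8**
Reactants: 15 (1R)-1-[(2R,4S,5S)-4-(naphthalen-2-ylmethoxy)-5-pentyloxolan-2-yl]dec-9-en-1-yl tetradecanoate
Product: 16 (1R)-1-[(2R,4S,5S)-4-hydroxy-5-pentyloxolan-2-yl]dec-9-en-1-yl tetradecanoate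
Conditions: DDQ, CH2Cl2–pH 7 phosphate buffer (10:1), 0 °C → rt
Reagents that add atoms: none
Why: Oxidative cleavage of the electron-rich naphthylmethyl ether by DDQ (hydride abstraction to the benzylic oxocarbenium ion, then hydrolysis) should free the C3 hydroxyl without touching the ester, the oxolane, the terminal alkene or any stereocentre.

**Compound list**
1 | 8-bromooct-1-ene | C=CCCCCCCBr | starting material
2 | (2R,2′R)-2,2′-bioxirane [(R,R)-1,2:3,4-diepoxybutane] | C1O[C@H]1[C@H]1CO1 | starting material
3 | oct-7-en-1-ylmagnesium bromide | C=CCCCCCC[Mg]Br | intermediate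
4 | (1R)-1-[(2R)-oxiran-2-yl]dec-9-en-1-ol | C=CCCCCCCC[C@@H](O)[C@H]1CO1 | intermediate
5 | (2R)-2-[(1R)-1-(methoxymethoxy)dec-9-en-1-yl]oxirane | C=CCCCCCCC[C@@H](OCOC)[C@H]1CO1 | intermediate
6 | heptanal | CCCCCCC=O | starting material
7 | (2R)-2-chloroheptanal | CCCCC[C@@H](Cl)C=O | intermediate
8 | lithium (2R,3R)-1-lithio-3-(methoxymethoxy)dodec-11-en-2-olate | C=CCCCCCCC[C@@H](OCOC)[C@H](O[Li])C[Li] | intermediate
9 | dilithium (6R,7S,9R,10R)-6-chloro-10-(methoxymethoxy)nonadec-18-ene-7,9-diolate | C=CCCCCCCC[C@@H](OCOC)[C@H](O[Li])C[C@H](O[Li])[C@H](Cl)CCCCC | intermediate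
10 | (6R,7S,9R,10R)-6-chloro-10-(methoxymethoxy)nonadec-18-ene-7,9-diol | C=CCCCCCCC[C@@H](OCOC)[C@H](O)C[C@H](O)[C@H](Cl)CCCCC | intermediate
11 | (2S,3S,5R)-5-[(1R)-1-(methoxymethoxy)dec-9-en-1-yl]-2-pentyloxolan-3-ol | C=CCCCCCCC[C@@H](OCOC)[C@H]1C[C@H](O)[C@H](CCCCC)O1 | intermediate
12 | 2-({[(2S,3S,5R)-5-[(1R)-1-(methoxymethoxy)dec-9-en-1-yl]-2-pentyloxolan-3-yl]oxy}methyl)naphthalene | C=CCCCCCCC[C@@H](OCOC)[C@H]1C[C@H](OCc2ccc3ccccc3c2)[C@H](CCCCC)O1 | intermediate
13 | (1R)-1-[(2R,4S,5S)-4-(naphthalen-2-ylmethoxy)-5-pentyloxolan-2-yl]dec-9-en-1-ol | C=CCCCCCCC[C@@H](O)[C@H]1C[C@H](OCc2ccc3ccccc3c2)[C@H](CCCCC)O1 | intermediate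
14 | tetradecanoyl chloride | CCCCCCCCCCCCCC(=O)Cl | starting material
15 | (1R)-1-[(2R,4S,5S)-4-(naphthalen-2-ylmethoxy)-5-pentyloxolan-2-yl]dec-9-en-1-yl tetradecanoate | C=CCCCCCCC[C@@H](OC(=O)CCCCCCCCCCCCC)[C@H]1C[C@H](OCc2ccc3ccccc3c2)[C@H](CCCCC)O1 | intermediate
16 | (1R)-1-[(2R,4S,5S)-4-hydroxy-5-pentyloxolan-2-yl]dec-9-en-1-yl tetradecanoate | C=CCCCCCCC[C@@H](OC(=O)CCCCCCCCCCCCC)[C@H]1C[C@H](O)[C@H](CCCCC)O1 | target

**Step count**
Total: 8 steps. Longest linear sequence: 7 steps (steps 1, 2, 4, 5, 6, 7, 8).

**Steps most likely to fail**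

Step 4. The strongly basic primary alkyllithium may deprotonate the α-chloro aldehyde instead of adding to it, or the epoxide may be cleaved with the wrong regiochemistry, so that little chloro diol is formed. The fallback sets out from 5 (with 7) and comes back at 11, and it replaces the carbanion by a much less basic enolate. LiAlH4 (THF, 0 °C) opens 5 at the terminal carbon to give (2R,3R)-3-(methoxymethoxy)dodec-11-en-2-ol F1, and Dess–Martin oxidation gives (3R)-3-(methoxymethoxy)dodec-11-en-2-one F2. The kinetic lithium enolate of F2 (LiN(i-Pr)2, THF, –78 °C, deprotonation at the methyl group) adds to 7 in a 1,2-anti-selective aldol reaction to give (6R,7S,10R)-6-chloro-7-hydroxy-10-(methoxymethoxy)nonadec-18-en-9-one F3. A 1,3-syn reduction (Et2BOMe, NaBH4, THF–MeOH, –78 °C, Narasaka–Prasad) sets the C5 centre and gives chloro diol 10, now isolated. Heating 10 in MeOH–H2O closes the oxolane to 11.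

Step 3. The α-chloro aldehyde may lose configurational purity by enolisation during isolation and handling, and material may be lost through its volatility. The fallback sets out from 6 and comes back at 7, and it moves all handling to the alcohol oxidation level. The same enamine chlorination is quenched reductively in the flask (NaBH4, MeOH, 0 °C) to give the configurationally stable (2R)-2-chloroheptan-1-ol F4, which can be purified and stored. A NaHCO3-buffered Dess–Martin oxidation (CH2Cl2, 0 °C) immediately before step 4 regenerates 7 as a dried solution.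

Step 1. The epoxy alkoxide formed first may scramble (Payne-type epoxide migration, opening of the second epoxide by bromide or by more Grignard reagent), which would destroy the epoxide that step 4 needs. The fallback sets out from 1 (through Grignard reagent 3) and comes back at 4, and no epoxide is present during the C–C bond formation. Li2CuCl4-catalysed coupling of 3 with an excess of commercial [(4R,5R)-2,2-dimethyl-1,3-dioxolane-4,5-diyl]bis(methylene) bis(4-methylbenzenesulfonate) (the D-threitol derivative) should give [(4R,5R)-2,2-dimethyl-5-(non-8-en-1-yl)-1,3-dioxolan-4-yl]methyl 4-methylbenzenesulfonate F5. Aqueous AcOH (60 °C) removes the acetonide to give (2R,3R)-2,3-dihydroxydodec-11-en-1-yl 4-methylbenzenesulfonate F6. K2CO3 in MeOH (0 °C) closes the terminal epoxide through the neighbouring hydroxyl to give 4.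

**Further compounds**
F1 | step 4 | (2R,3R)-3-(methoxymethoxy)dodec-11-en-2-ol | C=CCCCCCCC[C@@H](OCOC)[C@@H](C)O
F2 | step 4 | (3R)-3-(methoxymethoxy)dodec-11-en-2-one | C=CCCCCCCC[C@@H](OCOC)C(C)=O
F3 | step 4 | (6R,7S,10R)-6-chloro-7-hydroxy-10-(methoxymethoxy)nonadec-18-en-9-one | C=CCCCCCCC[C@@H](OCOC)C(=O)C[C@H](O)[C@H](Cl)CCCCC
F4 | step 3 | (2R)-2-chloroheptan-1-ol | CCCCC[C@@H](Cl)CO
F5 | step 1 | [(4R,5R)-2,2-dimethyl-5-(non-8-en-1-yl)-1,3-dioxolan-4-yl]methyl 4-methylbenzenesulfonate | C=CCCCCCCC[C@H]1OC(C)(C)O[C@@H]1COS(=O)(=O)c2ccc(C)cc2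
F6 | step 1 | (2R,3R)-2,3-dihydroxydodec-11-en-1-yl 4-methylbenzenesulfonate | C=CCCCCCCC[C@@H](O)[C@H](O)COS(=O)(=O)c1ccc(C)cc1
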